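**Plan**

- Retrosynthesis: the C2–H of the pyridine is traced back to a C2 oxygen (a 2-pyridone, removable as its triflate). The pyridone ring is then cut at C3–C4 and C5–C6 into a 2-azadiene and an alkyne.
- Enabling feature: with the ring numbered N1, C2, C3 (decyl), C4, C5 (decanoyl), C6, the atoms C4–C5 plus the exocyclic ketone are an alk-1-yn-3-one. C6–N1–C2–C3 with its decyl chain is dodecanamide carrying one extra formyl-level carbon on nitrogen, and an oxygen at C2 turns that four-atom unit into an electron-rich diene.
- Forward order: dodecanamide is taken to its N-acylformamidine and then to the silyloxy azadiene (steps 1–2). Decanal is ethynylated and oxidised to dodec-1-yn-3-one (steps 3–4). The two halves are joined and the only ring is formed in step 5. The C2 oxygen is removed by triflation and palladium/formate reduction (steps 6–7).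
- Stereochemistry: the target has no stereocentre. The diene geometry, the racemic carbinol of step 3 and the two sp3 centres of the cycloadduct are all transient.

Key step: step 5

Remark on the chemistry: diene 4 is moisture-sensitive and is assumed to be carried into step 5 as the crude concentrate under argon. The 2-silyloxypyridine 10 is assumed to be cleaved by the dilute-acid work-up.

**Step 1**
Reactants: 1 dodecanamide; 2 N,N-dimethylformamide dimethyl acetal
Product: 3 (E)-N-[(dimethylamino)methylidene]dodecanamide
Conditions: 2 (1.5 equiv), toluene, 100 °C, MeOH distilled off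
Reagents that add atoms: N,N-dimethylformamide dimethyl acetal (2), COC(OC)N(C)C
Why: Amide–amide acetal condensation, in which the acetal ionises to a methoxy-iminium ion that is captured by the primary amide nitrogen and loss of the second methanol gives the conjugated (E)-N-acylformamidine, the equilibrium being pulled over by removal of methanol.

**Step 2**
Reactants: 3 (E)-N-[(dimethylamino)methylidene]dodecanamide
Product: 4 (E)-N'-[(Z)-1-(tert-butyldimethylsilyloxy)dodec-1-enyl]-N,N-dimethylformimidamide (the 2-azadiene)
Conditions: TBSOTf (1.1 equiv), Et3N (1.5 equiv), Et2O, 0 °C to rt, argon; lower ammonium triflate layer removed, ether layer concentrated, used crude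
Reagents that add atoms: tert-butyldimethylsilyl trifluoromethanesulfonate, CC(C)(C)[Si](C)(C)OS(=O)(=O)C(F)(F)F
Why: Soft enolisation with O-silylation, in which the silyl triflate silylates the acyl oxygen, triethylamine removes the acidified α-proton, and the resulting silyl ketene N,O-acetal is the 1-dimethylamino-3-silyloxy-2-azadiene, expected with the decyl chain cis to the silyloxy group (Z) as is usual for amide-type enolisation.

**Step 3**
Reactants: 5 decanal; 6 ethynylmagnesium bromide
Product: 7 (±)-dodec-1-yn-3-ol
Conditions: 6 (0.5 M in THF, 1.2 equiv), THF, 0 °C to rt; then cold 1 M HCl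
Reagents that add atoms: ethynylmagnesium bromide (6), C#C[Mg]Br
Why: Grignard 1,2-addition of the acetylide to the unhindered aldehyde; the carbinol centre is formed racemic, which is of no consequence because it is oxidised in step 4.

**Step 4**
Reactants: 7 (±)-dodec-1-yn-3-ol
Product: 8 dodec-1-yn-3-one
Conditions: activated MnO2 (15 equiv), CH2Cl2, rt; filtered through Celite
Reagents that add atoms: none
Why: MnO2 oxidation of an activated (propargylic) alcohol to the ynone under neutral, non-aqueous, heterogeneous conditions, chosen because the terminal ynone is a strong Michael acceptor that should not meet base or nucleophiles.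

**Step 5**
Reactants: 4 (E)-N'-[(Z)-1-(tert-butyldimethylsilyloxy)dodec-1-enyl]-N,N-dimethylformimidamide; 8 dodec-1-yn-3-one
Product: 11 5-decanoyl-3-decylpyridin-2(1H)-one, via dihydropyridine cycloadduct 9 (not isolated), via 2-silyloxypyridine 10 (not isolated)
Conditions: 8 (1.5 equiv, added slowly), toluene, 0 °C to rt, then 60 °C; then 1 M HCl, THF, rt
Reagents that add atoms: none
Why: The electron-rich 2-azadiene 4 (a silyl ketene N,O-acetal conjugated through nitrogen with a formamidine) should combine with the electron-poor alkyne of 8 in a normal-electron-demand hetero-Diels–Alder reaction, either concerted and asynchronous or as Michael addition followed by Mannich-type closure of the allenolate onto the amidinium carbon; the closest known reaction type is the cycloaddition of 1-dimethylamino-3-silyloxy-2-azadienes with propiolates, acetylenedicarboxylates and acetylenic ketones. The pyridine ring is closed by this intermolecular [4+2] event, which forms both C3–C4 and C5–C6 and turns two acyclic halves into the six-membered ring in one operation. Cycloadduct 9 should then lose dimethylamine by 1,4-elimination (C3–H and C6–NMe2) to give the aromatic 2-silyloxypyridine 10, and dilute acid removes the labile O-silyl group to leave the pyridone tautomer 11. The two sp3 centres of 9 are formed without control and are both erased on aromatisation, so no stereocentre has to be set. The selectivity that matters is regiochemical: the diene terminus with the largest HOMO coefficient is the decyl-bearing ketene-acetal carbon, which bonds to the unsubstituted, electrophilic β-carbon of the ynone, while the amidine carbon bonds to the α-carbon, placing the acyl group at C5 and hydrogen at C4. The (Z)-geometry of 4 keeps the decyl chain on the outside of the s-cis diene, where it does not hinder the approach of the alkyne.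

**Step 6**
Reactants: 11 5-decanoyl-3-decylpyridin-2(1H)-one
Product: 12 5-decanoyl-3-decylpyridin-2-yl trifluoromethanesulfonate
Conditions: Tf2O (1.2 equiv), pyridine (2.5 equiv), CH2Cl2, 0 °C
Reagents that add atoms: trifluoromethanesulfonic anhydride, O=S(=O)(OS(=O)(=O)C(F)(F)F)C(F)(F)F
Why: O-Sulfonylation of the 2-pyridone through its ambident amide oxygen with triflic anhydride, which is fast at 0 °C, whereas the alkyl ketone is not enolised by pyridine under these conditions and should stay intact.

**Step 7**
Reactants: 12 5-decanoyl-3-decylpyridin-2-yl trifluoromethanesulfonate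
Product: 13 1-(5-decylpyridin-3-yl)decan-1-one (3-decanoyl-5-decylpyridine, the target)
Conditions: Pd(OAc)2 (5 mol %), 1,1'-bis(diphenylphosphino)ferrocene (6 mol %), HCO2H (2 equiv), Et3N (3 equiv), DMF, 60 °C
Reagents that add atoms: none
Why: Palladium-catalysed formate reduction of a heteroaryl triflate, in which oxidative addition of the C2–O bond to zerovalent palladium, exchange of triflate for formate, decarboxylation to the aryl palladium hydride and reductive elimination deliver C2–H, while the ketone, the alkyl chains and the pyridine ring are inert to these conditions.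

**Compound list**

1 | dodecanamide | CCCCCCCCCCCC(N)=O | starting material
2 | N,N-dimethylformamide dimethyl acetal | COC(OC)N(C)C | starting material
3 | (E)-N-[(dimethylamino)methylidene]dodecanamide | CCCCCCCCCCCC(=O)/N=C/N(C)C | intermediate
4 | (E)-N'-[(Z)-1-(tert-butyldimethylsilyloxy)dodec-1-enyl]-N,N-dimethylformimidamide | CCCCCCCCCC/C=C(\O[Si](C)(C)C(C)(C)C)/N=C/N(C)C | intermediate
5 | decanal | CCCCCCCCCC=O | starting material
6 | ethynylmagnesium bromide | C#C[Mg]Br | starting material
7 | (±)-dodec-1-yn-3-ol (racemic) | C#CC(O)CCCCCCCCC | intermediate
8 | dodec-1-yn-3-one | C#CC(=O)CCCCCCCCC | intermediate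
9 | 1-[6-(tert-butyldimethylsilyloxy)-5-decyl-2-(dimethylamino)-2,5-dihydropyridin-3-yl]decan-1-one (dihydropyridine cycloadduct, mixture of diastereomers, not isolated) | CCCCCCCCCCC1C=C(C(=O)CCCCCCCCC)C(N(C)C)N=C1O[Si](C)(C)C(C)(C)C | intermediate
10 | 1-[6-(tert-butyldimethylsilyloxy)-5-decylpyridin-3-yl]decan-1-one (2-silyloxypyridine, not isolated) | CCCCCCCCCCc1cc(C(=O)CCCCCCCCC)cnc1O[Si](C)(C)C(C)(C)C | intermediate
11 | 5-decanoyl-3-decylpyridin-2(1H)-one | O=c1[nH]cc(C(=O)CCCCCCCCC)cc1CCCCCCCCCC | intermediate
12 | 5-decanoyl-3-decylpyridin-2-yl trifluoromethanesulfonate | CCCCCCCCCCc1cc(C(=O)CCCCCCCCC)cnc1OS(=O)(=O)C(F)(F)F | intermediate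
13 | 1-(5-decylpyridin-3-yl)decan-1-one | CCCCCCCCCCc1cncc(C(=O)CCCCCCCCC)c1 | target

**Step count and risks**

Total step count: 7. Longest linear sequence: 5 steps (1, 2, 5, 6, 7 from dodecanamide, or equally 3, 4, 5, 6, 7 from decanal).

Steps most likely to fail:

Step 5. The dimethylamine liberated on aromatisation may add in conjugate fashion to unreacted ynone, and the terminal ynone may oligomerise or the diene may hydrolyse before the two meet, so the cycloaddition could stall at low conversion. The fallback sets out from 4 and keeps the same ring-forming bonds but brings in the C5 carbonyl as an ester, converting it to the ketone only after the C2 oxygen has been removed. Diene 4 would be combined with an excess of methyl propiolate (toluene, rt to 60 °C, then dilute HCl), which should pass through methyl 6-(tert-butyldimethylsilyloxy)-5-decyl-2-(dimethylamino)-2,5-dihydropyridine-3-carboxylate F1 and methyl 6-(tert-butyldimethylsilyloxy)-5-decylpyridine-3-carboxylate F2 to methyl 5-decyl-6-oxo-1,6-dihydropyridine-3-carboxylate F3. Triflation as in step 6 should give methyl 5-decyl-6-(trifluoromethylsulfonyloxy)pyridine-3-carboxylate F4, and formate reduction as in step 7 should give methyl 5-decylpyridine-3-carboxylate F5. Treatment with N,O-dimethylhydroxylamine hydrochloride and iPrMgCl in THF at −20 °C should give 5-decyl-N-methoxy-N-methylpyridine-3-carboxamide F6, and nonylmagnesium bromide in THF at 0 °C should then give the ketone. The fallback comes back to the route at 13.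

Step 2. Hydrolytic loss of the silyl group during isolation would return 3, since the long-chain diene cannot be distilled conveniently and does not tolerate silica. The fallback sets out from 3 and changes the diene to a bulkier silyl ketene aminal that should be more robust to handling. Triisopropylsilyl trifluoromethanesulfonate and Et3N in Et2O should give (E)-N'-[(Z)-1-(triisopropylsilyloxy)dodec-1-enyl]-N,N-dimethylformimidamide F7. This would be combined with 8 as in step 5, passing through 1-[5-decyl-2-(dimethylamino)-6-(triisopropylsilyloxy)-2,5-dihydropyridin-3-yl]decan-1-one F8 and 1-[5-decyl-6-(triisopropylsilyloxy)pyridin-3-yl]decan-1-one F9, and acidic desilylation brings it back to the route at 11.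

Step 4. Oxidation on the MnO2 surface may be incomplete, and the electrophilic terminal ynone may be lost by oligomerisation during long contact with the oxidant or on chromatography. The fallback sets out from 6 and replaces addition/oxidation by acylation at the ketone oxidation level. Reagent 6 would be added in THF at 0 °C to N-methoxy-N-methyldecanamide F10 (prepared from decanoyl chloride, N,O-dimethylhydroxylamine hydrochloride and pyridine in CH2Cl2). An inverse quench into cold aqueous NaHSO4 protonates the released hydroxylamine before it can add to the ynone. This comes back to the route at 8.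

**Further compounds**

F1 | step 5 | methyl 6-(tert-butyldimethylsilyloxy)-5-decyl-2-(dimethylamino)-2,5-dihydropyridine-3-carboxylate | CCCCCCCCCCC1C=C(C(=O)OC)C(N(C)C)N=C1O[Si](C)(C)C(C)(C)C
F2 | step 5 | methyl 6-(tert-butyldimethylsilyloxy)-5-decylpyridine-3-carboxylate | CCCCCCCCCCc1cc(C(=O)OC)cnc1O[Si](C)(C)C(C)(C)C
F3 | step 5 | methyl 5-decyl-6-oxo-1,6-dihydropyridine-3-carboxylate | CCCCCCCCCCc1cc(C(=O)OC)c[nH]c1=O
F4 | step 5 | methyl 5-decyl-6-(trifluoromethylsulfonyloxy)pyridine-3-carboxylate | CCCCCCCCCCc1cc(C(=O)OC)cnc1OS(=O)(=O)C(F)(F)F
F5 | step 5 | methyl 5-decylpyridine-3-carboxylate | CCCCCCCCCCc1cncc(C(=O)OC)c1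
F6 | step 5 | 5-decyl-N-methoxy-N-methylpyridine-3-carboxamide | CCCCCCCCCCc1cncc(C(=O)N(C)OC)c1
F7 | step 2 | (E)-N'-[(Z)-1-(triisopropylsilyloxy)dodec-1-enyl]-N,N-dimethylformimidamide | CCCCCCCCCC/C=C(\O[Si](C(C)C)(C(C)C)C(C)C)/N=C/N(C)C
F8 | step 2 | 1-[5-decyl-2-(dimethylamino)-6-(triisopropylsilyloxy)-2,5-dihydropyridin-3-yl]decan-1-one | CCCCCCCCCCC1C=C(C(=O)CCCCCCCCC)C(N(C)C)N=C1O[Si](C(C)C)(C(C)C)C(C)C
F9 | step 2 | 1-[5-decyl-6-(triisopropylsilyloxy)pyridin-3-yl]decan-1-one | CCCCCCCCCCc1cc(C(=O)CCCCCCCCC)cnc1O[Si](C(C)C)(C(C)C)C(C)C
F10 | step 4 | N-methoxy-N-methyldecanamide | CCCCCCCCCC(=O)N(C)OC
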